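**Remark (assumption and numbering).** Compound 1 is taken to be the commercial levorotatory bicyclic lactone diol with the configuration of its SMILES. Prostaglandin numbering is used throughout (C1 lactone carbonyl, C5=C6 Z olefin, C8 and C12 ring carbons carrying the two arms, C9 ketone, C11 acetoxy carbon, C13=C14 E olefin, C15 lactone carbinol carbon). The carboxyl carbon of the acetic acid arm of 1 lies outside this numbering and is lost as CO2 in step 14.

## Analysis of the target

The target is the 11-acetate of a prostaglandin E2 1,15-lactone: a cyclopentanone (ring A, C8–C12) trans-fused through C8 and C12 to a 13-membered lactone (ring B: C1–C8, C12–C15 and the ring oxygen). Ring B holds a Z olefin at C5=C6 and an E olefin at C13=C14, and the pentyl group C16–C20 sits on C15. There are four stereocentres. C8, C11 and C12 are contiguous on ring A (8R, 11R, 12R), with the C8 arm and the C11 acetoxy group both trans to the C12 arm. C15 (S) is an allylic carbinol carbon separated from the ring by the E olefin, so it cannot be set by relay from ring A. The sensitive groups are the β-acetoxy ketone (C9/C11, which loses acetic acid to a cyclopentenone), the enolisable C8, the allylic C15–O bond of the lactone, and the pair of esters, which excludes hydroxide or hydride once both are in place. The difficulty is twofold: the oxygens at C9, C11 and C15 end in three different states (ketone, acetate, lactone) and must be told apart, and a 13-membered ring containing a Z olefin has to be closed without scrambling it. The strategy rests on the bond C6–C7: C7 is a methylene on ring carbon C8, C6 is an sp2 carbon of the Z olefin of ring B, and in lactone diol 1 this same C7 already carries a carboxyl carbon that can leave as CO2.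

## Retrosynthetic reasoning

**22 to 20.** The C9 ketone is made last. A β-acetoxy ketone with an enolisable C8 would not survive a cathode, nucleophilic catalysts or base. So 22 is traced to the C9 alcohol 21 and this to its silyl ether 20; forward, an acidic desilylation and a neutral alcohol oxidation.

**20 to 19 (the strategic cut).** Ring B is opened at C6–C7. Cutting the lactone C1–O bond instead would require the C15 hydroxyl to be acylated in the ring-closing step in the presence of other oxygen functions. A cut at C5=C6 would leave the olefin geometry to be decided during or after ring closure. Cutting C6–C7 lets the C15 ester be made intermolecularly on a single free hydroxyl and lets the Z olefin arrive preformed as the Z-vinyl iodide of 19. The sp3 partner C7 is a primary carbon whose carboxyl group is already present in 1. Forward, the phthalimide ester and the vinyl iodide of 19 must be joined at nickel by decarboxylative coupling with loss of iodide.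

**19 to 17 and 18.** The redox-active ester is cut at its N–O acyl bond to acid 17 and N-hydroxyphthalimide 18. It is made last before the ring closure because such esters tolerate neither nucleophiles nor base.

**17 to 14.** Acid 17 comes from its 4-methoxybenzyl ester 16 by acidolysis, the one unmasking that spares an acetate, an allylic ester, a vinyl iodide and a hindered silyl ether. The acetate of 16 is cut back to the C11 alcohol 15 and this to the triethylsilyl ether 14. C11 is silylated as triethylsilyl and C9 as tert-butyldimethylsilyl so that C11 can be freed alone.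

**14 to 9 and 13.** The C15–O acyl bond is cut to allylic alcohol 9 and (Z)-6-iodohex-5-enoic acid 13. In 9 the C15 hydroxyl is the only free one, so no protecting group is spent on it.

**13 to 10.** The Z-vinyl iodide 13 is traced to iodoalkyne 12 (syn addition of hydrogen) and this to hex-5-ynoic acid 10 through its dianion 11.

**9 to 6 and 7.** C15 is set by catalyst-controlled reduction of enone 8. The E olefin C13=C14 is cut to aldehyde 6 and phosphonate 7.

**6 to 1.** Aldehyde 6 comes from the primary triethylsilyl ether of 5 by direct oxidation. Compound 5 comes from hydroxy ester 4, and 4 from the bis-silyl lactone 2 by saponification and alkylation of the carboxylate 3. The lactone must be opened here, before any acetate or C15 ester exists, because its opening needs hydroxide. Compound 2 is the bis-silyl ether of 1, which supplies C8, C9, C11 and C12 with the correct configuration.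

## Alternatives that were turned down

**Alternative 1:** Here ring A is not bought but made. Two molecules of succinaldehyde A1 are joined under amino-acid enamine catalysis and then an ammonium-salt aldol condensation. This forms C8–C9 and C11=C12 and gives the bicyclic lactol enal A2, in which the C9 oxygen already bridges to C6.
- For it: two steps from a C4 feedstock and no chiral building block. The lactol carbon C6 of A2 is ready for a Z-selective Wittig reaction, and the enal of A2 accepts the lower chain by conjugate addition with C12 trans to C8.
- Against it for this target: A2 has no oxygen at C11, so that oxygen must be introduced after the conjugate addition by oxidative cleavage and ketone reduction. The dimerisation competes with oligomerisation of A1. C15 has to be brought in on a separately prepared enantioenriched lower-chain nucleophile. An acetate cannot sit at C11 during the ylide step. The ring would still have to be closed by lactonisation onto C15 while the Wittig reaction has just freed the C9 hydroxyl, which competes as a lactonisation site.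
- Comparison: it is stronger in step count to the carbon skeleton and uses only precedented reactions. The chosen route offers in exchange all ring stereocentres from compound 1, an unambiguous intermolecular esterification at C15, and a ring closure at carbon that does not depend on telling three hydroxyls apart at the end.

**Alternative 2:** The cut is at C8–C12. The silyl ketene acetal of the nine-membered allylic lactone A3 (carbonyl C7, ring oxygen on C14, Z olefin C12=C13) undergoes an Ireland–Claisen rearrangement to the cyclopentanecarboxylic acid A4.
- For it: one step closes ring A, sets C12 by chirality transfer from C14, and delivers the E olefin C13=C14 with the complete lower chain and C15 in place.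
- Against it: in A4 the carboxyl group on C8 is cis to the C12 arm, so C8 must later be epimerised. The carboxyl carbon of A4 is C7 itself, so the whole upper chain C6–C1 with its Z olefin must still be built by reduction and chain extension. The carbohydrate-derived lactone A3 needs a long sequence and a medium-ring lactonisation. Ring B is still unmade.
- Comparison: it is the more instructive construction of ring A, but at least twice as long. The chosen route buys ring A and spends its effort on ring B.

**Alternative 3:** The cut is at C5–C6 as a triple bond. The diyne A5 (but-2-ynyl on C8, hept-5-ynoate on the C15 oxygen) is closed to the cycloalkyne A7 by the alkylidyne catalyst A6, a hexavalent molybdenum complex of formula Mo(CC6H4OCH3)(OSi(C6H5)3)3. A syn semihydrogenation of A7 would then give the Z olefin.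
- For it: alkyne metathesis with catalyst A6 is reversible and tolerates the ketone, the acetate and the E olefin. The Z geometry follows from syn hydrogenation. The closure runs on the C9 ketone itself, so no silyl ether or late oxidation is needed.
- Against it: the but-2-ynyl arm on C8 of A5 must be built by a multi-step homologation of the lactone carbon of 1 or by an enolate alkylation in a three-component assembly. The catalyst A6 is sensitive to air and moisture. A separate semihydrogenation of A7 is needed beside an E olefin. The β-acetoxy ketone is carried through more steps.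
- Comparison: it is stronger in certainty, since each step belongs to a known reaction class. The chosen route closes ring B in one operation with the Z olefin already fixed, uses a simple nickel salt and current in place of catalyst A6, and uses the acetic acid arm of 1 as it is. Its price is a ring closure that goes beyond known chemistry.

Key step: step 14

## Route

**Step 1**
Reactants: 1 (3aR,4S,5R,6aS)-5-hydroxy-4-(hydroxymethyl)hexahydro-2H-cyclopenta[b]furan-2-one (bicyclic lactone diol)
Product: 2 bis(triethylsilyl) ether of 1 (C11 and C13 oxygens silylated)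
Conditions: Et3SiCl (2.4 equiv), imidazole (4 equiv), DMF, 0 °C to rt
Reagents that add atoms: chlorotriethylsilane, CC[Si](Cl)(CC)CC
Why: Standard silylation of a primary and an unhindered secondary alcohol; the triethylsilyl group is chosen so that the primary ether can later be oxidised directly and the C11 ether can be removed beside a tert-butyldimethylsilyl ether.

**Step 2**
Reactants: 2 bis(triethylsilyl) lactone
Product: 4 4-methoxybenzyl ester of the opened hydroxy acid (C9 hydroxyl free; C11 and C13 triethylsilyl ethers), via potassium hydroxy carboxylate 3 (not isolated)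
Conditions: KOH (1.1 equiv), THF/H2O, 0 °C to rt; evaporate, toluene azeotrope; 4-MeOC6H4CH2Cl (1.3 equiv), n-Bu4NI (cat.), DMF, rt; used at once
Reagents that add atoms: potassium hydroxide, [K+].[OH-]; 4-methoxybenzyl chloride, COc1ccc(CCl)cc1
Why: Saponification of the γ-lactone followed by O-alkylation of the carboxylate, which is far more nucleophilic than the neutral C9 hydroxyl; no stereocentre is touched, and the ester is carried on immediately because a cis γ-hydroxy ester can re-close.

**Step 3**
Reactants: 4 hydroxy 4-methoxybenzyl ester
Product: 5 C9 tert-butyldimethylsilyl ether of 4 (C9 OTBS, C11 OTES, C13 OTES, 4-methoxybenzyl ester)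
Conditions: t-BuMe2SiOSO2CF3 (1.3 equiv), 2,6-lutidine (2.5 equiv), CH2Cl2, −78 to 0 °C
Reagents that add atoms: tert-butyldimethylsilyl trifluoromethanesulfonate, CC(C)(C)[Si](C)(C)OS(=O)(=O)C(F)(F)F
Why: Silyl triflate silylation of the hindered C9 hydroxyl is fast at low temperature and outruns lactonisation; the triethylsilyl ethers and the ester are inert.

**Step 4**
Reactants: 5 tris-silyl ester
Product: 6 C13 aldehyde (C9 OTBS, C11 OTES, 4-methoxybenzyl ester)
Conditions: (COCl)2 (4 equiv), DMSO (8 equiv), CH2Cl2, −78 to −40 °C; Et3N (12 equiv), −78 °C to rt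
Reagents that add atoms: none
Why: Swern oxidation applied directly to a primary triethylsilyl ether: the activated sulfoxide cleaves the unhindered primary Si–O bond and oxidises that carbon, while the secondary triethylsilyl and tert-butyldimethylsilyl ethers are too hindered to react; C12 already has its more stable trans,trans arrangement.

**Step 5**
Reactants: 6 aldehyde; 7 dimethyl (2-oxoheptyl)phosphonate
Product: 8 (13E)-15-enone (C9 OTBS, C11 OTES, 4-methoxybenzyl ester)
Conditions: 7 (1.3 equiv), LiCl, i-Pr2NEt, MeCN, rt
Reagents that add atoms: none
Why: Horner–Wadsworth–Emmons olefination under Masamune–Roush conditions gives the E enone; the mild amine base avoids β-elimination of the C11 silyloxy group.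

**Step 6**
Reactants: 8 enone
Product: 9 (15S)-allylic alcohol (C9 OTBS, C11 OTES, 4-methoxybenzyl ester)
Conditions: (R)-2-methyl-CBS-oxazaborolidine (0.5 equiv), catecholborane (2 equiv), toluene, −78 °C
Reagents that add atoms: none
Why: Corey–Bakshi–Shibata reduction; the alkenyl group acts as the large substituent, so the R catalyst delivers hydride to the face that gives 15S under reagent control, and the low temperature keeps the reduction 1,2 and spares the ester.

**Step 7**
Reactants: 10 hex-5-ynoic acid
Product: 12 6-iodohex-5-ynoic acid, via dilithium alkynide carboxylate 11 (not isolated)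
Conditions: n-C4H9Li (2.1 equiv), THF, −78 to −20 °C; I2 (1.05 equiv), −78 °C; aq HCl, Na2S2O3 wash
Reagents that add atoms: iodine, II
Why: Double deprotonation gives the carboxylate acetylide (the alkyne C–H is far more acidic than the α-C–H of a carboxylate), and iodination of a lithium acetylide is a textbook route to 1-iodoalkynes.

**Step 8**
Reactants: 12 6-iodohex-5-ynoic acid
Product: 13 (Z)-6-iodohex-5-enoic acid
Conditions: 2-nitrobenzenesulfonylhydrazide (2.5 equiv), Et3N (5 equiv), THF/i-PrOH, rt, dark
Reagents that add atoms: none
Why: Diimide generated in the flask adds hydrogen syn to the iodoalkyne and leaves the C–I bond intact, which fixes the Z geometry of the future C5=C6 olefin; the alkyne reacts faster than the vinyl iodide formed.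

**Step 9**
Reactants: 9 (15S)-allylic alcohol; 13 (Z)-6-iodohex-5-enoic acid
Product: 14 C15 (Z)-6-iodohex-5-enoate (C9 OTBS, C11 OTES, 4-methoxybenzyl ester)
Conditions: 13 (1.3 equiv), EDC·HCl (1.5 equiv), DMAP (0.3 equiv), CH2Cl2, 0 °C to rt
Reagents that add atoms: none
Why: Steglich esterification of the only free hydroxyl; acylation at oxygen keeps the C15 configuration.

**Step 10**
Reactants: 14 triethylsilyl ether
Product: 15 C11 alcohol (C9 OTBS, C15 iodohexenoate, 4-methoxybenzyl ester)
Conditions: PPTS (0.2 equiv), MeOH/CH2Cl2, 0 °C
Reagents that add atoms: none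
Why: Mild acid methanolysis removes a secondary triethylsilyl ether much faster than the hindered secondary tert-butyldimethylsilyl ether at C9; esters and the vinyl iodide are untouched.

**Step 11**
Reactants: 15 C11 alcohol
Product: 16 C11 acetate (C9 OTBS, C15 iodohexenoate, 4-methoxybenzyl ester)
Conditions: Ac2O, pyridine, DMAP (cat.), CH2Cl2, rt
Reagents that add atoms: acetic anhydride, CC(=O)OC(C)=O
Why: Standard acetylation of the single free secondary hydroxyl with retention at C11.

**Step 12**
Reactants: 16 4-methoxybenzyl ester
Product: 17 carboxylic acid (C9 OTBS, C11 OAc, C15 iodohexenoate, free CH2CO2H on C8)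
Conditions: CF3CO2H/CH2Cl2 (1:10), anisole (5 equiv), 0 °C, short reaction time
Reagents that add atoms: none
Why: Acidolysis of the 4-methoxybenzyl ester through the stabilised benzylic cation, which anisole traps; under anhydrous conditions at 0 °C the hindered silyl ether, the acetate, the allylic ester and the vinyl iodide should remain.

**Step 13**
Reactants: 17 carboxylic acid; 18 N-hydroxyphthalimide
Product: 19 N-acyloxyphthalimide of 17 (redox-active ester on C7; Z-vinyl iodide at C6 on the C15 ester arm)
Conditions: 18 (1.1 equiv), i-PrN=C=N-i-Pr (1.1 equiv), DMAP (0.1 equiv), CH2Cl2, rt, dark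
Reagents that add atoms: none
Why: Carbodiimide coupling of an unhindered acid with the acidic N–OH group; no free hydroxyl is present, so no lactone can form.

**Step 14**
Reactants: 19 redox-active ester with Z-vinyl iodide
Product: 20 9-O-tert-butyldimethylsilyl macrolide (13-membered lactone, 5Z,13E, C11 OAc)
Conditions: NiCl2(glyme) (20 mol %), 2,2'-bipyridine (24 mol %), AgNO3 (30 mol %), LiCl, DMF, magnesium anode, reticulated vitreous carbon cathode, constant current, 19 added by syringe pump to about 2 mM, rt
Reagents that add atoms: none
Why: Proposed new method: the closest known reaction is the intermolecular nickel-electrocatalytic decarboxylative alkenylation of N-acyloxyphthalimides with alkenyl halides, and placing both partners in one molecule to close a macrocycle has not been shown. Cathodic reduction of the divalent nickel bipyridine complex gives low-valent (zerovalent or monovalent) nickel, which inserts into the C6–I bond with retention of the Z geometry, and electron transfer to the phthalimide ester releases phthalimide anion, CO2 and the primary C7 radical. The alkenylnickel captures this radical to a trivalent alkyl(alkenyl)nickel, formally a 14-membered nickelacycle, and reductive elimination forms C6–C7; the 13-membered ring therefore closes by reductive elimination at the metal and not by a 13-endo radical addition to an olefin. No stereocentre is formed, since C7 is a methylene group and C8, C11, C12 and C15 are not involved. The step needs ring closure to beat oligomerisation and simple reduction of either terminus, which slow addition, high dilution and low current density favour, helped by the two arms being held trans-1,2 on ring A and stiffened by two olefins. It also needs the Z olefin to be kept, which follows from stereoretentive insertion and reductive elimination, and C–I insertion to be preferred over attack on the C15 allylic ester, which rests on the much higher reactivity of a vinyl iodide than of a 1,3-dialkyl allylic carboxylate. The C7 radical has no fast escape route, because attack on C13=C14 would be 4-exo or 5-endo, C9 is a silyl ether and not a carbonyl, and the neutral medium leaves the acetate alone.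

**Step 15**
Reactants: 20 silyl-protected macrolide
Product: 21 9-hydroxy macrolide (9α-OH, C11 OAc)
Conditions: HF·pyridine, pyridine, THF, 0 °C to rt
Reagents that add atoms: none
Why: Acidic fluoride cleaves the secondary silyl ether; the non-basic medium prevents acetyl migration from the C11 oxygen to the cis C9 oxygen and leaves the lactone intact.

**Step 16**
Reactants: 21 9-hydroxy macrolide
Product: 22 target, the 11-acetate of the 9-oxo 1,15-lactone (CNP0241847.1)
Conditions: Dess–Martin periodinane (1.5 equiv), NaHCO3, CH2Cl2, 0 °C to rt
Reagents that add atoms: none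
Why: Dess–Martin oxidation under buffered, near-neutral conditions gives the ketone without elimination of the β-acetoxy group and without epimerisation at C8, where the trans arrangement is in any case the more stable one.

## Compound list

1 | (3aR,4S,5R,6aS)-5-hydroxy-4-(hydroxymethyl)hexahydro-2H-cyclopenta[b]furan-2-one (bicyclic lactone diol) | O=C1C[C@H]2[C@@H](O1)C[C@@H](O)[C@@H]2CO | starting material
2 | bis(triethylsilyl) ether of 1 (C11 and C13 oxygens) | O=C1C[C@H]2[C@@H](O1)C[C@@H](O[Si](CC)(CC)CC)[C@@H]2CO[Si](CC)(CC)CC | intermediate
3 | potassium carboxylate of the opened lactone (C9 OH cis to the C8 acetate arm, C11 OTES, C13 OTES) | CC[Si](CC)(CC)OC[C@H]1[C@H](O[Si](CC)(CC)CC)C[C@H](O)[C@@H]1CC(=O)[O-].[K+] | intermediate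
4 | 4-methoxybenzyl ester of the opened hydroxy acid (C9 OH, C11 OTES, C13 OTES) | CC[Si](CC)(CC)OC[C@H]1[C@H](O[Si](CC)(CC)CC)C[C@H](O)[C@@H]1CC(=O)OCc2ccc(OC)cc2 | intermediate
5 | C9 tert-butyldimethylsilyl ether of 4 | CC[Si](CC)(CC)OC[C@H]1[C@H](O[Si](CC)(CC)CC)C[C@H](O[Si](C)(C)C(C)(C)C)[C@@H]1CC(=O)OCc2ccc(OC)cc2 | intermediate
6 | C13 aldehyde (C9 OTBS, C11 OTES, 4-methoxybenzyl ester) | O=C[C@H]1[C@H](O[Si](CC)(CC)CC)C[C@H](O[Si](C)(C)C(C)(C)C)[C@@H]1CC(=O)OCc2ccc(OC)cc2 | intermediate
7 | dimethyl (2-oxoheptyl)phosphonate | CCCCCC(=O)CP(=O)(OC)OC | starting material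
8 | (13E)-15-enone (C9 OTBS, C11 OTES, 4-methoxybenzyl ester) | CCCCCC(=O)/C=C/[C@H]1[C@H](O[Si](CC)(CC)CC)C[C@H](O[Si](C)(C)C(C)(C)C)[C@@H]1CC(=O)OCc2ccc(OC)cc2 | intermediate
9 | (15S)-allylic alcohol (C9 OTBS, C11 OTES, 4-methoxybenzyl ester) | CCCCC[C@H](O)/C=C/[C@H]1[C@H](O[Si](CC)(CC)CC)C[C@H](O[Si](C)(C)C(C)(C)C)[C@@H]1CC(=O)OCc2ccc(OC)cc2 | intermediate
10 | hex-5-ynoic acid | C#CCCCC(=O)O | starting material
11 | dilithium salt of hex-5-ynoic acid (lithium carboxylate, lithium acetylide) | [Li]C#CCCCC(=O)O[Li] | intermediate
12 | 6-iodohex-5-ynoic acid | IC#CCCCC(=O)O | intermediate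
13 | (Z)-6-iodohex-5-enoic acid | OC(=O)CCC/C=C\I | intermediate
14 | C15 (Z)-6-iodohex-5-enoate of 9 (C9 OTBS, C11 OTES, 4-methoxybenzyl ester) | CCCCC[C@H](OC(=O)CCC/C=C\I)/C=C/[C@H]1[C@H](O[Si](CC)(CC)CC)C[C@H](O[Si](C)(C)C(C)(C)C)[C@@H]1CC(=O)OCc2ccc(OC)cc2 | intermediate
15 | C11 alcohol (C9 OTBS, C15 iodohexenoate, 4-methoxybenzyl ester) | CCCCC[C@H](OC(=O)CCC/C=C\I)/C=C/[C@H]1[C@H](O)C[C@H](O[Si](C)(C)C(C)(C)C)[C@@H]1CC(=O)OCc2ccc(OC)cc2 | intermediate
16 | C11 acetate (C9 OTBS, C15 iodohexenoate, 4-methoxybenzyl ester) | CCCCC[C@H](OC(=O)CCC/C=C\I)/C=C/[C@H]1[C@H](OC(C)=O)C[C@H](O[Si](C)(C)C(C)(C)C)[C@@H]1CC(=O)OCc2ccc(OC)cc2 | intermediate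
17 | carboxylic acid (C9 OTBS, C11 OAc, C15 iodohexenoate) | CCCCC[C@H](OC(=O)CCC/C=C\I)/C=C/[C@H]1[C@H](OC(C)=O)C[C@H](O[Si](C)(C)C(C)(C)C)[C@@H]1CC(=O)O | intermediate
18 | N-hydroxyphthalimide | ON1C(=O)c2ccccc2C1=O | starting material
19 | N-acyloxyphthalimide of 17 (precursor of the key step) | CCCCC[C@H](OC(=O)CCC/C=C\I)/C=C/[C@H]1[C@H](OC(C)=O)C[C@H](O[Si](C)(C)C(C)(C)C)[C@@H]1CC(=O)ON1C(=O)c2ccccc2C1=O | intermediate
20 | 9-O-tert-butyldimethylsilyl macrolide (5Z,13E; C11 OAc) | CCCCC[C@H]1/C=C/[C@H]2[C@H](OC(C)=O)C[C@H](O[Si](C)(C)C(C)(C)C)[C@@H]2C/C=C\CCCC(=O)O1 | intermediate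
21 | 9α-hydroxy macrolide (C11 OAc) | CCCCC[C@H]1/C=C/[C@H]2[C@H](OC(C)=O)C[C@H](O)[C@@H]2C/C=C\CCCC(=O)O1 | intermediate
22 | target, 11-acetate of the 9-oxo 1,15-lactone | CCCCC[C@H]1/C=C/[C@H]2[C@H](OC(C)=O)CC(=O)[C@@H]2C/C=C\CCCC(=O)O1 | target

## Step count and risks

Total: 16 steps. Longest linear sequence: 14 steps (steps 1–6 and 9–16 from compound 1); steps 7 and 8 make the side-arm acid 13.

**Step 14 (key step).** The seco compound may couple between molecules and oligomerise instead of closing. Either terminus may simply be reduced (C7 radical to a methyl group, C6–I to C6–H). Low-valent nickel may ionise the allylic ester at C15. The alkenylnickel may isomerise and erode the Z geometry. All follow from the slow capture of a tethered radical across a large ring.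

Fallback, from 5 back to 20: the C6–C7 bond is formed by the known intermolecular reaction and ring B is closed at the lactone bond instead. The 4-methoxybenzyl ester of 5 is saponified (LiOH, THF/H2O) to the tris-silyl acid F1, which is converted with 18 and diisopropylcarbodiimide into the N-acyloxyphthalimide F2. Acid 13 is methylated (CH3I, K2CO3, DMF) to methyl (Z)-6-iodohex-5-enoate F3. F2 is coupled with an excess of F3 under the conditions of step 14 without dilution, to give the upper-chain methyl ester F4. The conditions of steps 4, 5 and 6 applied to F4 should give in turn the aldehyde F5, the enone F6 and the (15S)-alcohol F7. Saponification of the methyl ester (LiOH) gives the seco acid F8, whose only free hydroxyl is at C15. Yamaguchi macrolactonisation (2,4,6-trichlorobenzoyl chloride, Et3N, then DMAP, toluene, high dilution) closes ring B to the macrolide C11 triethylsilyl ether F9. Removal of the triethylsilyl group (PPTS, MeOH) gives the C11 alcohol F10, and acetylation as in step 11 reaches 20.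

**Step 2.** The γ-hydroxy ester 4 may re-close to the lactone with loss of the benzylic alcohol, since the C9 hydroxyl is cis to the ester arm. Hydroxide may also start to cleave the primary triethylsilyl ether.

Fallback, from 2 to 5: reverse the order so that the C9 hydroxyl is never free beside an ester. Saponify 2 to 3, dry the salt and silylate exhaustively (t-BuMe2SiCl, imidazole, DMF) to the silyl ether silyl ester F11. Hydrolyse the labile silyl ester on mild aqueous work-up to the acid F1 (the same compound as in the fallback for step 14). Alkylate its carboxylate (4-methoxybenzyl chloride, Cs2CO3, DMF) to 5.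

**Step 4.** The direct oxidation may stall at the silyl ether or also attack the secondary triethylsilyl ether at C11. The β-silyloxy aldehyde may lose the C11 oxygen by elimination under the amine.

Fallback, from 5 to 6: separate deprotection from oxidation. Cleave the primary triethylsilyl ether selectively (HF·pyridine buffered with pyridine, THF, 0 °C) to the primary alcohol F12. Oxidise at once with Dess–Martin periodinane, before the alcohol can lactonise onto the ester arm.

**Step 6.** Facial selectivity at C15 may be poor, because the nearest stereocentre is three bonds away and control is by the catalyst alone. Some 1,4-reduction of the enone may compete.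

Fallback, from 8 to 14: reduce 8 without selectivity by Luche reduction (NaBH4, CeCl3·7H2O, MeOH, −20 °C) and separate the two alcohols. The 15S alcohol is 9 and enters step 9. The 15R epimer F13 is esterified with 13 under Mitsunobu conditions (PPh3, diisopropyl azodicarboxylate), which inverts C15 and gives 14 directly.

## Further compounds

F1 | step 14 | tris-silyl acid (C9 OTBS, C11 OTES, C13 OTES, free CH2CO2H on C8) | CC[Si](CC)(CC)OC[C@H]1[C@H](O[Si](CC)(CC)CC)C[C@H](O[Si](C)(C)C(C)(C)C)[C@@H]1CC(=O)O
F2 | step 14 | N-acyloxyphthalimide of F1 | CC[Si](CC)(CC)OC[C@H]1[C@H](O[Si](CC)(CC)CC)C[C@H](O[Si](C)(C)C(C)(C)C)[C@@H]1CC(=O)ON2C(=O)c3ccccc3C2=O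
F3 | step 14 | methyl (Z)-6-iodohex-5-enoate | COC(=O)CCC/C=C\I
F4 | step 14 | upper-chain methyl ester (5Z; C9 OTBS, C11 OTES, C13 OTES) | CC[Si](CC)(CC)OC[C@H]1[C@H](O[Si](CC)(CC)CC)C[C@H](O[Si](C)(C)C(C)(C)C)[C@@H]1C/C=C\CCCC(=O)OC
F5 | step 14 | C13 aldehyde with upper chain (5Z; C9 OTBS, C11 OTES, methyl ester) | O=C[C@H]1[C@H](O[Si](CC)(CC)CC)C[C@H](O[Si](C)(C)C(C)(C)C)[C@@H]1C/C=C\CCCC(=O)OC
F6 | step 14 | (5Z,13E)-15-enone methyl ester (C9 OTBS, C11 OTES) | CCCCCC(=O)/C=C/[C@H]1[C@H](O[Si](CC)(CC)CC)C[C@H](O[Si](C)(C)C(C)(C)C)[C@@H]1C/C=C\CCCC(=O)OC
F7 | step 14 | (15S)-alcohol methyl ester (5Z,13E; C9 OTBS, C11 OTES) | CCCCC[C@H](O)/C=C/[C@H]1[C@H](O[Si](CC)(CC)CC)C[C@H](O[Si](C)(C)C(C)(C)C)[C@@H]1C/C=C\CCCC(=O)OC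
F8 | step 14 | seco acid (15S-OH; C9 OTBS, C11 OTES) | CCCCC[C@H](O)/C=C/[C@H]1[C@H](O[Si](CC)(CC)CC)C[C@H](O[Si](C)(C)C(C)(C)C)[C@@H]1C/C=C\CCCC(=O)O
F9 | step 14 | macrolide C11 triethylsilyl ether (C9 OTBS) | CCCCC[C@H]1/C=C/[C@H]2[C@H](O[Si](CC)(CC)CC)C[C@H](O[Si](C)(C)C(C)(C)C)[C@@H]2C/C=C\CCCC(=O)O1
F10 | step 14 | macrolide C11 alcohol (C9 OTBS) | CCCCC[C@H]1/C=C/[C@H]2[C@H](O)C[C@H](O[Si](C)(C)C(C)(C)C)[C@@H]2C/C=C\CCCC(=O)O1
F11 | step 2 | tert-butyldimethylsilyl ester of F1 (C9 OTBS, C11 OTES, C13 OTES) | CC[Si](CC)(CC)OC[C@H]1[C@H](O[Si](CC)(CC)CC)C[C@H](O[Si](C)(C)C(C)(C)C)[C@@H]1CC(=O)O[Si](C)(C)C(C)(C)C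
F12 | step 4 | C13 primary alcohol (C9 OTBS, C11 OTES, 4-methoxybenzyl ester) | OC[C@H]1[C@H](O[Si](CC)(CC)CC)C[C@H](O[Si](C)(C)C(C)(C)C)[C@@H]1CC(=O)OCc2ccc(OC)cc2
F13 | step 6 | (15R)-allylic alcohol, C15 epimer of 9 | CCCCC[C@@H](O)/C=C/[C@H]1[C@H](O[Si](CC)(CC)CC)C[C@H](O[Si](C)(C)C(C)(C)C)[C@@H]1CC(=O)OCc2ccc(OC)cc2
A1 | alternative 1 | succinaldehyde | O=CCCC=O
A2 | alternative 1 | (3aR,6aS)-2-hydroxy-3,3a,6,6a-tetrahydro-2H-cyclopenta[b]furan-5-carbaldehyde (bicyclic lactol enal) | O=CC1=C[C@H]2CC(O)O[C@H]2C1
A3 | alternative 2 | nine-membered allylic lactone (carbonyl C7, C9 ketal, C11 OTBS, Z olefin C12=C13, ring oxygen on C14, C15 4-methoxybenzyl ether) | O=C1CC2(OCCO2)C[C@@H](O[Si](C)(C)C(C)(C)C)/C=C\[C@H](O1)[C@@H](OCc3ccc(OC)cc3)CCCCC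
A4 | alternative 2 | cis-2-alkenylcyclopentanecarboxylic acid (C7 acid on C8, C9 ketal, C11 OTBS, lower chain on C12) | CCCCC[C@H](OCc1ccc(OC)cc1)/C=C/[C@H]1[C@H](O[Si](C)(C)C(C)(C)C)CC2(OCCO2)[C@H]1C(=O)O
A5 | alternative 3 | diyne (but-2-ynyl on C8, hept-5-ynoate on the C15 oxygen, C9 ketone, C11 OAc) | CCCCC[C@H](OC(=O)CCCC#CC)/C=C/[C@H]1[C@H](OC(C)=O)CC(=O)[C@@H]1CC#CC
A6 | alternative 3 | molybdenum alkylidyne Mo(CC6H4OCH3)(OSi(C6H5)3)3 | COc1ccc(cc1)C#[Mo](O[Si](c1ccccc1)(c1ccccc1)c1ccccc1)(O[Si](c1ccccc1)(c1ccccc1)c1ccccc1)O[Si](c1ccccc1)(c1ccccc1)c1ccccc1
A7 | alternative 3 | 5,6-didehydro analogue of the target (13-membered cycloalkyne lactone) | CCCCC[C@H]1/C=C/[C@H]2[C@H](OC(C)=O)CC(=O)[C@@H]2CC#CCCCC(=O)O1
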